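Everything rests on building ring A de novo onto the intact (R)-piperidine: a thermal benzannulation of a siloxyalkyne with 3-methoxycyclobutenone. It exploits the 1,3,5-oxygenation of ring A (C5, C7, C8a) with C8 between two oxygens: one operation forms C8–C8a and C6–C7, re-closes C4a–C8a, and delivers the C5 methoxy, a free C8a phenol and a silylated C7 oxygen, already differentiated. The precursor is the triisopropylsilyl ynol ether of (R)-N-Boc-2-ethynylpiperidine, made from the pipecolate ester without touching the stereocentre. The free phenol then directs formylation to C4a; an ynone closes the pyranone ring, and silyl and Boc groups leave last.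

Key step: step 4

Remark on numbering: ring A and the pyranone ring carry flavone numbers (O1, C2, C3, C4, C4a, C5 to C8, C8a) and the piperidine carbon on C8 is C2'. With these numbers the ketene carbonyl carbon of the key step becomes C8a, so the cycloaddition forms C8–C8a and C6–C7 and the electrocyclisation re-forms C4a–C8a. Only this assignment leaves the free phenol where the pyranone must close and the silyl ether on O7.

Assumption: methyl (R)-N-Boc-pipecolate 1 is purchased as such; it is the methyl ester of commercial (R)-N-Boc-pipecolic acid.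

Step 1
Reactants: 1 methyl (2R)-1-(tert-butoxycarbonyl)piperidine-2-carboxylate
Product: 3 tert-butyl (2R)-2-ethynylpiperidine-1-carboxylate, via aldehyde 2 (not isolated)
Conditions: i-Bu2AlH, CH2Cl2, −78 °C; then MeOH, K2CO3, MeC(O)C(N2)P(O)(OMe)2, −78 °C → rt
Reagents that add atoms: dimethyl (1-diazo-2-oxopropyl)phosphonate, CC(=O)C(=[N+]=[N-])P(=O)(OC)OC
Why: Partial hydride reduction of the ester stops at the aluminium hemiacetal at −78 °C, and the aldehyde released by methanol is trapped at once in a Seyferth–Gilbert homologation (Ohira–Bestmann variant), so the configurationally fragile α-amino aldehyde is never isolated and the C2' centre should be carried through unchanged.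

Step 2
Reactants: 3 tert-butyl (2R)-2-ethynylpiperidine-1-carboxylate
Product: 6 tert-butyl (2R)-2-[(triisopropylsilyloxy)ethynyl]piperidine-1-carboxylate, via lithium acetylide 4 (not isolated), via lithium ynolate 5 (not isolated)
Conditions: n-BuLi, THF, −78 °C; LiOOt-Bu (from t-BuOOH and LiN(SiMe3)2), −78 → 0 °C; TIPSCl, −78 → 0 °C
Reagents that add atoms: tert-butyl hydroperoxide, CC(C)(C)OO; triisopropylsilyl chloride, CC(C)[Si](Cl)(C(C)C)C(C)C
Why: Electrophilic oxygenation of the lithium acetylide by lithium tert-butyl peroxide gives the ynolate, which the bulky chlorosilane silylates on oxygen to the isolable triisopropylsilyl ynol ether, while one equivalent of base at −78 °C removes only the acetylenic proton and leaves the propargylic stereocentre alone.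

Step 3
Reactants: 7 3-ethoxycyclobut-2-en-1-one
Product: 8 3-methoxycyclobut-2-en-1-one
Conditions: MeOH (solvent), pyridinium p-toluenesulfonate (cat.), rt; EtOH removed by repeated concentration from MeOH
Reagents that add atoms: methanol, CO
Why: Acid-catalysed transetherification of the vinylogous ester (addition of methanol at C3, loss of ethanol) exchanges the alkoxy group without touching a C–C bond, and the large excess of methanol drives the equilibrium.

Step 4
Reactants: 6 tert-butyl (2R)-2-[(triisopropylsilyloxy)ethynyl]piperidine-1-carboxylate; 8 3-methoxycyclobut-2-en-1-one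
Product: 13 tert-butyl (2R)-2-[2-hydroxy-4-methoxy-6-(triisopropylsilyloxy)phenyl]piperidine-1-carboxylate, via vinylketene 9 (not isolated), via vinylcyclobutenone 10 (not isolated), via dienylketene 11 (not isolated), via cyclohexadienone 12 (not isolated)
Conditions: 8 (1.2 equiv), degassed toluene, 80 → 110 °C, sealed tube
Reagents that add atoms: none
Why: On heating, 8 undergoes 4π electrocyclic opening of its C(=O)–CH2 bond to (1-methoxyethenyl)ketene 9, which adds to ynol ether 6 in a [2+2] cycloaddition (new bonds C8–C8a and C6–C7) to give 10; 4π opening of 10 to dienylketene 11, 6π electrocyclisation (re-forming C4a–C8a) to 12 and tautomerisation should then give phenol 13. The closest known reaction is of exactly this type, the Danheiser benzannulation of cyclobutenones with trialkylsilyloxyalkynes, which delivers resorcinol monosilyl ethers. Ring A, the only ring formed, closes by the thermal disrotatory 6π electrocyclisation of the dienylketene and is locked by aromatisation. No stereocentre is created: the transient sp3 carbon of 10 vanishes on ring opening, and the (R)-centre C2' is a spectator that meets neither acid nor base. The step needs one regiochemical outcome in the [2+2] addition, and the polarised ynol ether secures it, because its nucleophilic carbon (the one bearing the piperidine) bonds to the electrophilic ketene carbonyl carbon; the piperidine therefore ends ortho to the free phenol at C8a, the silyloxy group lands on C7 and the methoxy group on C5.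

Step 5
Reactants: 13 tert-butyl (2R)-2-[2-hydroxy-4-methoxy-6-(triisopropylsilyloxy)phenyl]piperidine-1-carboxylate
Product: 15 tert-butyl (2R)-2-[3-formyl-2-hydroxy-4-methoxy-6-(triisopropylsilyloxy)phenyl]piperidine-1-carboxylate, via hydroxymethyl phenol 14 (not isolated)
Conditions: MgCl2, Et3N, (CH2O)n, MeCN, reflux; cold dilute aqueous acid work-up
Reagents that add atoms: paraformaldehyde (as formaldehyde), C=O
Why: In the Casnati–Skattebøl ortho-formylation the magnesium phenoxide binds formaldehyde and delivers it only to the one free ortho carbon (C4a), a second formaldehyde oxidises the benzylic alkoxide by hydride transfer, and the mildly basic medium should spare the carbamate and the aryl silyl ether.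

Step 6
Reactants: 15 tert-butyl (2R)-2-[3-formyl-2-hydroxy-4-methoxy-6-(triisopropylsilyloxy)phenyl]piperidine-1-carboxylate; 16 phenylacetylene
Product: 18 tert-butyl (2R)-2-[2-hydroxy-3-(1-hydroxy-3-phenylprop-2-yn-1-yl)-4-methoxy-6-(triisopropylsilyloxy)phenyl]piperidine-1-carboxylate as a mixture of carbinol epimers, via lithium phenylacetylide 17 (not isolated)
Conditions: 16 (3 equiv), n-BuLi (2.8 equiv), THF, −78 °C; then 15, −78 → 0 °C; aq. NH4Cl; crude 18 taken on directly
Reagents that add atoms: none
Why: One equivalent of the alkynyllithium deprotonates the phenol and a second undergoes 1,2-addition to the aldehyde, the carbamate and silyl ether being inert to this nucleophile at low temperature; the new carbinol centre is not controlled and does not need to be, because step 7 removes it.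

Step 7
Reactants: 18 tert-butyl (2R)-2-[2-hydroxy-3-(1-hydroxy-3-phenylprop-2-yn-1-yl)-4-methoxy-6-(triisopropylsilyloxy)phenyl]piperidine-1-carboxylate
Product: 19 tert-butyl (2R)-2-[2-hydroxy-4-methoxy-3-(3-phenylprop-2-ynoyl)-6-(triisopropylsilyloxy)phenyl]piperidine-1-carboxylate
Conditions: activated MnO2 (excess), CH2Cl2, rt
Reagents that add atoms: none
Why: Oxidation of a doubly activated (benzylic and propargylic) alcohol by activated MnO2 proceeds under neutral conditions that should spare the phenol, the carbamate and the silyl ether, and it erases the uncontrolled carbinol centre.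

Step 8
Reactants: 19 tert-butyl (2R)-2-[2-hydroxy-4-methoxy-3-(3-phenylprop-2-ynoyl)-6-(triisopropylsilyloxy)phenyl]piperidine-1-carboxylate
Product: 22 tert-butyl (2R)-2-(7-hydroxy-5-methoxy-4-oxo-2-phenyl-4H-chromen-8-yl)piperidine-1-carboxylate, via enaminone 20 (not isolated), via silyl flavone 21 (not isolated)
Conditions: Et2NH, EtOH, 60 °C; concentrate; then Bu4NF, THF, 0 °C → rt; aq. NH4Cl
Reagents that add atoms: none
Why: Conjugate addition of diethylamine to the ynone gives a β-amino enone whose β-carbon is then attacked by the ortho phenol with loss of the amine (oxa-Michael addition–elimination), which enforces 6-endo closure to the chromone and excludes the 5-exo aurone, and fluoride then cleaves the aryl silyl ether while the nitrogen is still protected.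

Step 9
Reactants: 22 tert-butyl (2R)-2-(7-hydroxy-5-methoxy-4-oxo-2-phenyl-4H-chromen-8-yl)piperidine-1-carboxylate
Product: 24 7-hydroxy-5-methoxy-2-phenyl-8-[(2R)-piperidin-2-yl]-4H-chromen-4-one (target), via hydrochloride salt 23 (not isolated)
Conditions: HCl (4 M in dioxane), CH2Cl2, 0 °C → rt; then cold aq. NaHCO3 to pH 7–8
Reagents that add atoms: none
Why: Acidolytic cleavage of the tert-butyl carbamate (loss of isobutene and CO2) frees the piperidine at room temperature, where the protonated chromone is deactivated towards tert-butylation and the o-hydroxybenzylic C–N bond should not ionise, and the brief cold neutralisation keeps the (R)-centre from retro-Mannich scrambling.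

Compound list
1 | methyl (2R)-1-(tert-butoxycarbonyl)piperidine-2-carboxylate | COC(=O)[C@H]1CCCCN1C(=O)OC(C)(C)C | starting material
2 | tert-butyl (2R)-2-formylpiperidine-1-carboxylate | O=C[C@H]1CCCCN1C(=O)OC(C)(C)C | intermediate (not isolated)
3 | tert-butyl (2R)-2-ethynylpiperidine-1-carboxylate | C#C[C@H]1CCCCN1C(=O)OC(C)(C)C | intermediate
4 | tert-butyl (2R)-2-(lithioethynyl)piperidine-1-carboxylate | [Li]C#C[C@H]1CCCCN1C(=O)OC(C)(C)C | intermediate (not isolated)
5 | lithium 2-[(2R)-1-(tert-butoxycarbonyl)piperidin-2-yl]ethynolate | [Li+].[O-]C#C[C@H]1CCCCN1C(=O)OC(C)(C)C | intermediate (not isolated)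
6 | tert-butyl (2R)-2-[(triisopropylsilyloxy)ethynyl]piperidine-1-carboxylate | CC(C)[Si](OC#C[C@H]1CCCCN1C(=O)OC(C)(C)C)(C(C)C)C(C)C | intermediate (precursor of the key step)
7 | 3-ethoxycyclobut-2-en-1-one | CCOC1=CC(=O)C1 | starting material
8 | 3-methoxycyclobut-2-en-1-one | COC1=CC(=O)C1 | intermediate (precursor of the key step)
9 | 3-methoxybuta-1,3-dien-1-one, the (1-methoxyethenyl)ketene | COC(=C)C=C=O | intermediate (not isolated)
10 | tert-butyl (2R)-2-[3-(1-methoxyethenyl)-4-oxo-2-(triisopropylsilyloxy)cyclobut-1-en-1-yl]piperidine-1-carboxylate, both epimers at the ring sp3 carbon | O=C1C(C(=C)OC)C(O[Si](C(C)C)(C(C)C)C(C)C)=C1[C@H]2CCCCN2C(=O)OC(C)(C)C | intermediate (not isolated)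
11 | tert-butyl (2R)-2-[(3E)-5-methoxy-1-oxo-3-(triisopropylsilyloxy)hexa-1,3,5-trien-2-yl]piperidine-1-carboxylate | O=C=C([C@H]1CCCCN1C(=O)OC(C)(C)C)/C(O[Si](C(C)C)(C(C)C)C(C)C)=C\C(OC)=C | intermediate (not isolated)
12 | tert-butyl (2R)-2-[4-methoxy-6-oxo-2-(triisopropylsilyloxy)cyclohexa-1,3-dien-1-yl]piperidine-1-carboxylate | O=C1CC(OC)=CC(O[Si](C(C)C)(C(C)C)C(C)C)=C1[C@H]2CCCCN2C(=O)OC(C)(C)C | intermediate (not isolated)
13 | tert-butyl (2R)-2-[2-hydroxy-4-methoxy-6-(triisopropylsilyloxy)phenyl]piperidine-1-carboxylate | COc1cc(O)c([C@H]2CCCCN2C(=O)OC(C)(C)C)c(O[Si](C(C)C)(C(C)C)C(C)C)c1 | intermediate (product of the key step)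
14 | tert-butyl (2R)-2-[2-hydroxy-3-(hydroxymethyl)-4-methoxy-6-(triisopropylsilyloxy)phenyl]piperidine-1-carboxylate, formed as its magnesium salt | COc1c(CO)c(O)c([C@H]2CCCCN2C(=O)OC(C)(C)C)c(O[Si](C(C)C)(C(C)C)C(C)C)c1 | intermediate (not isolated)
15 | tert-butyl (2R)-2-[3-formyl-2-hydroxy-4-methoxy-6-(triisopropylsilyloxy)phenyl]piperidine-1-carboxylate | COc1c(C=O)c(O)c([C@H]2CCCCN2C(=O)OC(C)(C)C)c(O[Si](C(C)C)(C(C)C)C(C)C)c1 | intermediate
16 | phenylacetylene | C#Cc1ccccc1 | starting material
17 | lithium phenylacetylide | [Li]C#Cc1ccccc1 | intermediate (not isolated)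
18 | tert-butyl (2R)-2-[2-hydroxy-3-(1-hydroxy-3-phenylprop-2-yn-1-yl)-4-methoxy-6-(triisopropylsilyloxy)phenyl]piperidine-1-carboxylate, both carbinol epimers | COc1c(C(O)C#Cc2ccccc2)c(O)c([C@H]3CCCCN3C(=O)OC(C)(C)C)c(O[Si](C(C)C)(C(C)C)C(C)C)c1 | intermediate
19 | tert-butyl (2R)-2-[2-hydroxy-4-methoxy-3-(3-phenylprop-2-ynoyl)-6-(triisopropylsilyloxy)phenyl]piperidine-1-carboxylate | COc1c(C(=O)C#Cc2ccccc2)c(O)c([C@H]3CCCCN3C(=O)OC(C)(C)C)c(O[Si](C(C)C)(C(C)C)C(C)C)c1 | intermediate
20 | tert-butyl (2R)-2-{3-[3-(diethylamino)-3-phenylprop-2-enoyl]-2-hydroxy-4-methoxy-6-(triisopropylsilyloxy)phenyl}piperidine-1-carboxylate, alkene geometry not defined | COc1c(C(=O)C=C(N(CC)CC)c2ccccc2)c(O)c([C@H]3CCCCN3C(=O)OC(C)(C)C)c(O[Si](C(C)C)(C(C)C)C(C)C)c1 | intermediate (not isolated)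
21 | tert-butyl (2R)-2-[5-methoxy-4-oxo-2-phenyl-7-(triisopropylsilyloxy)-4H-chromen-8-yl]piperidine-1-carboxylate | COc1cc(O[Si](C(C)C)(C(C)C)C(C)C)c([C@H]2CCCCN2C(=O)OC(C)(C)C)c2oc(-c3ccccc3)cc(=O)c12 | intermediate (not isolated)
22 | tert-butyl (2R)-2-(7-hydroxy-5-methoxy-4-oxo-2-phenyl-4H-chromen-8-yl)piperidine-1-carboxylate | COc1cc(O)c([C@H]2CCCCN2C(=O)OC(C)(C)C)c2oc(-c3ccccc3)cc(=O)c12 | intermediate
23 | (2R)-2-(7-hydroxy-5-methoxy-4-oxo-2-phenyl-4H-chromen-8-yl)piperidinium chloride | COc1cc(O)c([C@H]2CCCC[NH2+]2)c2oc(-c3ccccc3)cc(=O)c12.[Cl-] | intermediate (not isolated)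
24 | 7-hydroxy-5-methoxy-2-phenyl-8-[(2R)-piperidin-2-yl]-4H-chromen-4-one | COc1cc(O)c([C@H]2CCCCN2)c2oc(-c3ccccc3)cc(=O)c12 | target
25 | 2,4,6-trihydroxybenzaldehyde | O=Cc1c(O)cc(O)cc1O | starting material (used only in the fallback for step 4)

Total step count: 9.
Longest linear sequence: 8 steps (1, 2, 4, 5, 6, 7, 8, 9, from 1 to 24); step 3 is the one-step side branch.

Steps most likely to fail

Risk 1, step 4. The [2+2] addition of the vinylketene to the α-branched, carbamate-flanked alkyne carbon may be too slow. The ketene would then be lost by dimerisation or by acylating the product phenol, or the ynol ether would decay thermally before it reacts. The fallback uses known chemistry and gives up the de novo ring: ring A is bought, and the C8–C2' bond and the stereocentre are made by addition of a Grignard reagent to a chiral N-sulfinyl imine. It sets out from 25 and comes back to the route at 13.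
- Selective methylation of the non-chelated para hydroxyl of 25 (MeI, K2CO3, acetone) should give 2,6-dihydroxy-4-methoxybenzaldehyde F1, and MOMCl with i-Pr2NEt its bis(methoxymethyl) ether F2.
- Condensation with (S)-tert-butanesulfinamide (Ti(OEt)4, THF) should give the N-sulfinyl aldimine F3.
- 4-Chlorobutylmagnesium bromide F4 (from 1-bromo-4-chlorobutane and Mg) should add to F3 in CH2Cl2 at −48 °C through the cyclic magnesium-chelated transition state to give the open-chain sulfinamide F5 with the R configuration at carbon. This sense has to be confirmed on the first run, because the ortho acetal groups may chelate; the (R)-sulfinamide is the remedy if it is reversed.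
- KOt-Bu in THF should close the ring by N-alkylation to the N-sulfinylpiperidine F6.
- HCl in MeOH should remove the sulfinyl group and both acetals to give the piperidinium chloride F7.
- Boc2O with NaHCO3 should give the symmetric N-Boc resorcinol F8, and one equivalent of TIPSCl with imidazole in DMF should silylate one of its two equivalent phenols to give 13.

Risk 2, step 2. Oxygen transfer to the acetylide may be incomplete, the ynolate may be silylated on carbon instead of oxygen, or the ynol ether may hydrolyse during isolation. The fallback is the Kowalski ester homologation, which reaches the same ynolate from the ester carbonyl and also by-passes step 1 with its sensitive aldehyde. It sets out from 1 and comes back at 6 by way of ynolate 5.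
- Dibromomethyllithium F9 (CH2Br2, lithium 2,2,6,6-tetramethylpiperidide, THF, −78 °C) should add to ester 1.
- LiN(SiMe3)2 then turns the dibromomethyl ketone into the lithium enolate of tert-butyl (2R)-2-(2,2-dibromoacetyl)piperidine-1-carboxylate F10.
- n-BuLi (−78 °C → rt) should trigger bromine–lithium exchange and 1,2-shift of the piperidinyl carbon with retention to give 5, which TIPSCl silylates on oxygen to 6.

Risk 3, step 3. Methanol may add to the strained carbonyl group and open the four-membered ring instead of exchanging the alkoxy group, and the volatile product may be lost on concentration. The fallback replaces the exchange by hydrolysis and O-alkylation. It sets out from 7 and comes back at 8.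
- Dilute aqueous HCl should hydrolyse the enol ether of 7 to cyclobutane-1,3-dione F11.
- Its enol should be O-methylated by Me3SiCHN2 in MeOH/Et2O at 0 °C to give 8.

Further compounds
F1 | step 4 | 2,6-dihydroxy-4-methoxybenzaldehyde | COc1cc(O)c(C=O)c(O)c1
F2 | step 4 | 4-methoxy-2,6-bis(methoxymethoxy)benzaldehyde | COCOc1cc(OC)cc(OCOC)c1C=O
F3 | step 4 | (S,E)-N-[4-methoxy-2,6-bis(methoxymethoxy)benzylidene]-2-methylpropane-2-sulfinamide | CC(C)(C)[S@](=O)/N=C/c1c(OCOC)cc(OC)cc1OCOC
F4 | step 4 | 4-chlorobutylmagnesium bromide | ClCCCC[Mg]Br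
F5 | step 4 | (S)-N-{(1R)-5-chloro-1-[4-methoxy-2,6-bis(methoxymethoxy)phenyl]pentyl}-2-methylpropane-2-sulfinamide | CC(C)(C)[S@](=O)N[C@H](CCCCCl)c1c(OCOC)cc(OC)cc1OCOC
F6 | step 4 | (2R)-1-[(S)-tert-butylsulfinyl]-2-[4-methoxy-2,6-bis(methoxymethoxy)phenyl]piperidine | CC(C)(C)[S@](=O)N1CCCC[C@@H]1c2c(OCOC)cc(OC)cc2OCOC
F7 | step 4 | (2R)-2-(2,6-dihydroxy-4-methoxyphenyl)piperidinium chloride | COc1cc(O)c([C@H]2CCCC[NH2+]2)c(O)c1.[Cl-]
F8 | step 4 | tert-butyl (2R)-2-(2,6-dihydroxy-4-methoxyphenyl)piperidine-1-carboxylate | COc1cc(O)c([C@H]2CCCCN2C(=O)OC(C)(C)C)c(O)c1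
F9 | step 2 | dibromomethyllithium | [Li]C(Br)Br
F10 | step 2 | lithium enolate of tert-butyl (2R)-2-(2,2-dibromoacetyl)piperidine-1-carboxylate | [Li+].[O-]C(=C(Br)Br)[C@H]1CCCCN1C(=O)OC(C)(C)C
F11 | step 3 | cyclobutane-1,3-dione | O=C1CC(=O)C1
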